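**Retrosynthetic overview**
1. Target ⇐ desilylation and C9 acylation ⇐ 9,10-diol ⇐ anti-dihydroxylation (outer-face epoxidation, then acid opening at C10 with inversion) of an E-9,10-olefinic germacranolide.
2. The γ-lactone is closed last, by oxidative lactonisation of an 8,12-diol on the finished ten-membered carbocycle.
3. Key step: the ten-membered ring is not made by macrocyclisation but by anionic oxy-Cope ring expansion of a trans-1,2-dialkenylcyclohexanol (C5–C10 cleaved, C7–C8 formed). This sets C7, C8 and the E-olefin and delivers the C5 enolate, which is hydroxylated at C6 in the same flask.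
4. The cyclohexanol comes from acetylide addition of enyne fragment 2 to ketone fragment 1. Fragment 1 is made from 2,6-dimethylcyclohexanone by decarboxylative asymmetric allylation (quaternary C10), allyl → formyl, equilibration of C4, and E-selective CHO → CH=CH–OPMB.
5. Ring order: six-membered carbocycle (purchased) → ten-membered carbocycle (ring expansion) → five-membered lactone.

Assumption: (2E)-3-methylpent-2-enoic acid is bought as the pure E isomer; the enantiomeric purity of the route is that of step 2 (high-80s % ee expected) unless a crystalline intermediate is recrystallised.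
Conventions: PMB = 4-methoxybenzyl, TBS = tert-butyldimethylsilyl. Ten-membered-ring compounds carry germacrane locants (ring C1–C10 with C5 the ketone carbon; C11–C13 the branch on C7, C12 oxygenated; C14 methyl on C10; C15 methyl on C4). Numbered building blocks stand under Reactants; the line "Reagents that add atoms" lists un-numbered reagents only.

**Fragment 1 (ketone)**

Step 1
Reactants: 1 2,6-dimethylcyclohexan-1-one (commercial cis/trans mixture); 2 allyl chloroformate
Product: 4 prop-2-en-1-yl 2,6-dimethylcyclohex-1-en-1-yl carbonate, via lithium enolate 3 (not isolated)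
Conditions: LiN(i-Pr)2, THF, 0 °C; TMEDA, then 2, −78 °C → rt
Reagents that add atoms: none
Why: Enolate O-acylation: the symmetrical ketone can give only one (tetrasubstituted) enolate, and the hard chloroformate acylates it on oxygen in THF/TMEDA to give the enol carbonate; the remaining C6 stereocentre is racemic here and is dealt with in step 4.

Step 2
Reactants: 4 prop-2-en-1-yl 2,6-dimethylcyclohex-1-en-1-yl carbonate
Product: 5 (2R)-2,6-dimethyl-2-(prop-2-en-1-yl)cyclohexan-1-one (C6 epimer mixture)
Conditions: Pd2(dba)3 (2.5 mol %), (R)-t-BuPHOX (6 mol %), THF, 25 °C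
Reagents that add atoms: none
Why: Tsuji decarboxylative asymmetric allylic alkylation: zerovalent palladium ionises the allyl carbonate, CO2 is lost and the PHOX-bound allylpalladium enolate forms the C–C bond on one enolate face, which sets the quaternary centre as R (ee in the high 80s is typical for α-methylcyclohexanone enol carbonates with this ligand class, the R ligand giving the R ketone), while C6 is deliberately left as an epimer mixture.

Step 3
Reactants: 5 (2R)-2,6-dimethyl-2-(prop-2-en-1-yl)cyclohexan-1-one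
Product: 6 (2R)-2,6-dimethyl-2-[(1E)-prop-1-en-1-yl]cyclohexan-1-one (C6 epimer mixture)
Conditions: RuHCl(CO)(PPh3)3 (5 mol %), toluene, 110 °C
Reagents that add atoms: none
Why: Ruthenium hydride catalysed olefin isomerisation (hydrometalation then β-hydride elimination) moves the terminal double bond one carbon inward to the E-propenyl group and cannot go further because C2 is quaternary; no stereocentre is touched.

Step 4
Reactants: 6 (2R)-2,6-dimethyl-2-[(1E)-prop-1-en-1-yl]cyclohexan-1-one
Product: 9 (1R,3S)-1,3-dimethyl-2-oxocyclohexane-1-carbaldehyde, via ozonide 7 (not isolated), via C3-epimeric keto aldehyde 8 (not isolated)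
Conditions: O3, CH2Cl2, −78 °C; PPh3, −78 °C → rt; then DBU (0.2 equiv), rt; chromatography (minor C3 epimer re-equilibrated)
Reagents that add atoms: ozone, [O-][O+]=O
Why: Ozonolysis (Criegee mechanism, reductive work-up) cuts the propenyl group to the formyl group, and base-mediated epimerisation at the only enolisable carbon C3 then funnels the mixture to the isomer that has both methyls equatorial and the small formyl group axial (A value about 0.7 against 1.7 kcal/mol for methyl, so about 6:1 or better), which is the 1R,3S compound.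

Step 5
Reactants: 9 (1R,3S)-1,3-dimethyl-2-oxocyclohexane-1-carbaldehyde; 10 2-(dichloromethyl)-4,4,5,5-tetramethyl-1,3,2-dioxaborolane
Product: 12 (2R,6S)-2,6-dimethyl-2-[(E)-2-(4,4,5,5-tetramethyl-1,3,2-dioxaborolan-2-yl)ethenyl]cyclohexan-1-one, via geminal dichromium reagent 11 (not isolated)
Conditions: CrCl2 (8 equiv), LiI (4 equiv), THF, 25 °C
Reagents that add atoms: none
Why: Takai–Utimoto olefination: the geminal dichromium species formed from 10 and divalent chromium adds to the aldehyde only (the hindered ketone is inert) and anti elimination from the less crowded adduct gives the E-alkenylboronate, typically >20:1 for α-branched aldehydes.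

Step 6
Reactants: 12 the E-alkenylboronate from step 5; 13 4-methoxybenzyl alcohol
Product: 14 (2R,6S)-2-[(E)-2-(4-methoxybenzyloxy)ethenyl]-2,6-dimethylcyclohexan-1-one
Conditions: Cu(OAc)2 (2 equiv), Et3N (4 equiv), 13 (10 equiv), 4 Å MS, CH2Cl2, 25 °C
Reagents that add atoms: none
Why: Chan–Lam–Evans oxidative C–O coupling: boron-to-copper transmetalation, alkoxide binding and reductive elimination give the enol ether with retention of the E geometry, at room temperature with Et3N as the only base so that C6 does not epimerise.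

**Fragment 2 (enyne)**

Step 7
Reactants: 13 4-methoxybenzyl alcohol; 15 2,3-dibromoprop-1-ene
Product: 17 1-{[(2-bromoprop-2-en-1-yl)oxy]methyl}-4-methoxybenzene, via sodium alkoxide 16 (not isolated)
Conditions: NaH, THF, 0 °C; then 15, n-Bu4NI (cat.), 0 °C → rt
Reagents that add atoms: none
Why: Williamson ether synthesis: SN2 displacement of the allylic bromide by the alkoxide, the vinylic bromide being inert.

Step 8
Reactants: 17 1-{[(2-bromoprop-2-en-1-yl)oxy]methyl}-4-methoxybenzene; 18 ethynyltrimethylsilane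
Product: 19 {3-[(4-methoxybenzyloxy)methyl]but-3-en-1-yn-1-yl}trimethylsilane
Conditions: Pd(PPh3)2Cl2 (3 mol %), CuI (6 mol %), i-Pr2NH, THF, 40 °C
Reagents that add atoms: none
Why: Sonogashira coupling of the alkenyl bromide with the terminal alkyne (oxidative addition, copper acetylide transmetalation, reductive elimination).

Step 9
Reactants: 19 {3-[(4-methoxybenzyloxy)methyl]but-3-en-1-yn-1-yl}trimethylsilane
Product: 20 1-methoxy-4-{[(2-methylidenebut-3-yn-1-yl)oxy]methyl}benzene
Conditions: K2CO3 (0.2 equiv), MeOH, 0 °C → rt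
Reagents that add atoms: none
Why: Base-catalysed methanolysis of the alkynyl C–Si bond (protodesilylation) leaves the terminal enyne.

**Union, ring expansion and endgame**

Step 10
Reactants: 20 the terminal enyne from step 9; 14 the enol ether ketone from step 6
Product: 22 (1R,2R,6S)-2-[(E)-2-(4-methoxybenzyloxy)ethenyl]-1-{3-[(4-methoxybenzyloxy)methyl]but-3-en-1-yn-1-yl}-2,6-dimethylcyclohexan-1-ol, via lithium acetylide 21 (not isolated)
Conditions: n-BuLi, THF, −78 °C; then 14, −78 → 0 °C; aq NH4Cl
Reagents that add atoms: none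
Why: 1,2-Addition of an alkynyllithium to a ketone: 14 sits in the chair with both methyls equatorial and the alkoxyvinyl group axial, so the slim nucleophile enters axially on the face opposite that group, which puts the alkynyl group trans to the alkoxyvinyl group and sets C1 (R).

Step 11
Reactants: 22 the propargylic alcohol from step 10
Product: 23 (1S,2R,6S)-2-[(E)-2-(4-methoxybenzyloxy)ethenyl]-1-{(1E)-3-[(4-methoxybenzyloxy)methyl]buta-1,3-dien-1-yl}-2,6-dimethylcyclohexan-1-ol
Conditions: NaAlH2(OCH2CH2OMe)2, THF, 0 → 40 °C; then H2O/aq NaOH work-up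
Reagents that add atoms: none
Why: Hydroxyl-directed trans-hydroalumination of a propargylic alcohol (hydride delivered within the alkoxyaluminate, then protonolysis) gives only the E-olefin and does not touch the 1,1-disubstituted olefin, the enol ether or the PMB ethers.

Step 12
Reactants: 23 the trans-1,2-dialkenylcyclohexanol from step 11
Product: 26 (4S,6S,7S,8S,9E)-6-hydroxy-8,12-bis(4-methoxybenzyloxy)germacra-9,11(13)-dien-5-one, via potassium alkoxide 24 (not isolated), via potassium enolate 25 (not isolated)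
Conditions: KH (1.3 equiv), 18-crown-6 (1.3 equiv), THF, 0 → 50 °C; then −78 °C, Davis oxaziridine (1.5 equiv); aq NH4Cl
Reagents that add atoms: 3-phenyl-2-(phenylsulfonyl)oxaziridine (Davis oxaziridine), O=S(=O)(c1ccccc1)N1OC1c1ccccc1
Why: Anionic oxy-Cope rearrangement followed by Davis enolate hydroxylation: the alkoxide rearranges through the chair transition state that has both alkenyl groups equatorial (the two axial methyls this requires are the reason for warming), so the two E-olefins translate the C5/C10 chirality into the 7,8-trans relationship and an E-9,10-olefin, and the resulting C5–C6 enolate is oxidised on its outer face, the inner one being blocked by the transannular olefin, which sets C6 as S.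

Step 13
Reactants: 26 the α-hydroxy ketone from step 12
Product: 27 (4S,6S,7R,8S,9E)-6-(tert-butyldimethylsilyloxy)-8,12-bis(4-methoxybenzyloxy)germacra-9,11(13)-dien-5-one
Conditions: TBSOTf (1.2 equiv), 2,6-lutidine, CH2Cl2, −78 → 0 °C
Reagents that add atoms: tert-butyldimethylsilyl triflate, CC(C)(C)[Si](C)(C)OS(=O)(=O)C(F)(F)F
Why: Silyl ether protection of the secondary α-ketol hydroxyl (silyl triflate with a hindered pyridine base) so that later only O8 can lactonise and only O9 can be acylated.

Step 14
Reactants: 27 the silyl ether from step 13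
Product: 28 (4S,6S,7R,8S,9E)-6-(tert-butyldimethylsilyloxy)-8,12-dihydroxygermacra-9,11(13)-dien-5-one
Conditions: DDQ (3 equiv), CH2Cl2/pH 7 phosphate buffer (10:1), 0 °C → rt
Reagents that add atoms: none
Why: Oxidative PMB ether cleavage: DDQ abstracts hydride from both electron-rich benzylic positions and water hydrolyses the oxocarbenium ions, while the silyl ether and the olefins are inert under buffered conditions.

Step 15
Reactants: 28 the 8,12-diol from step 14
Product: 31 (4S,6S,7R,8S,9E)-6-(tert-butyldimethylsilyloxy)-5-oxogermacra-9,11(13)-dien-12,8-olide, via hydroxy enal 29 (not isolated), via lactol 30 (not isolated)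
Conditions: TEMPO (0.2 equiv), PhI(OAc)2 (3 equiv), CH2Cl2, 25 °C
Reagents that add atoms: none
Why: Oxoammonium (TEMPO) oxidative lactonisation of a 1,4-diol: the primary allylic alcohol is oxidised first, the aldehyde is captured by the only free hydroxyl (O8) as the lactol and a second oxidation gives the α-methylene γ-lactone, trans-fused because C7 and C8 were set in step 12.

Step 16
Reactants: 31 the dienolide from step 15
Product: 32 (4S,6S,7R,8R,9S,10S)-6-(tert-butyldimethylsilyloxy)-9,10-epoxy-5-oxogermacr-11(13)-en-12,8-olide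
Conditions: mCPBA (1.2 equiv), CH2Cl2, 0 °C
Reagents that add atoms: 3-chloroperoxybenzoic acid, OOC(=O)c1cccc(Cl)c1
Why: Prilezhaev epoxidation of the only electron-rich olefin (the lactone methylene is deactivated) on the outer face of the E-cyclodecene, whose conformation is fixed by A(1,3) strain (H8 eclipses the olefin and the ring carbon C7 covers the inner face), giving the 9S,10S epoxide.

Step 17
Reactants: 32 the epoxide from step 16
Product: 33 (4S,6S,7R,8R,9S,10R)-6-(tert-butyldimethylsilyloxy)-9,10-dihydroxy-5-oxogermacr-11(13)-en-12,8-olide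
Conditions: HClO4 (5 mol %), THF/H2O (3:1), 0 °C
Reagents that add atoms: water, O
Why: Acid-catalysed epoxide hydrolysis: the protonated epoxide opens at the tertiary carbon C10 with inversion, by backside attack of water or of the transannular C5 carbonyl oxygen followed by opening of the resulting hemiketal (both give the same result), while C9 keeps the epoxide oxygen, so the 9S,10R diol is formed.

Step 18
Reactants: 33 the 9,10-diol from step 17; 34 (2E)-3-methylpent-2-enoic acid
Product: 36 (4S,6S,7R,8R,9S,10R)-6-(tert-butyldimethylsilyloxy)-10-hydroxy-9-[(2E)-3-methylpent-2-enoyloxy]-5-oxogermacr-11(13)-en-12,8-olide, via mixed anhydride 35 (not isolated)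
Conditions: 34 (3 equiv), 2,4,6-Cl3C6H2COCl (3 equiv), Et3N, toluene, rt; then 33, DMAP, rt
Reagents that add atoms: none
Why: Yamaguchi esterification: DMAP transfers the enoyl group from the mixed anhydride to the only acylable hydroxyl, the secondary O9 (O10 is tertiary and O6 is silylated), without touching any stereocentre.

Step 19
Reactants: 36 the silylated ester from step 18
Product: 37 (4S,6S,7S,8R,9S,10R)-6,10-dihydroxy-9-[(2E)-3-methylpent-2-enoyloxy]-5-oxogermacr-11(13)-en-12,8-olide (CNP0197047.1)
Conditions: HF·pyridine, THF/pyridine, 0 °C → rt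
Reagents that add atoms: none
Why: Fluoride-driven silyl ether cleavage (Si–F bond formation) under buffered non-basic conditions that spare the enoate, the α-methylene lactone and the α-ketol, giving the target.

**Compound list**
1 | 2,6-dimethylcyclohexan-1-one (cis/trans mixture) | CC1CCCC(C)C1=O | starting material
2 | allyl chloroformate | C=CCOC(=O)Cl | starting material
3 | lithium 2,6-dimethylcyclohex-1-en-1-olate (racemic) | CC1CCCC(C)=C1[O-].[Li+] | intermediate (not isolated)
4 | prop-2-en-1-yl 2,6-dimethylcyclohex-1-en-1-yl carbonate (racemic) | C=CCOC(=O)OC1=C(C)CCCC1C | intermediate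
5 | (2R)-2,6-dimethyl-2-(prop-2-en-1-yl)cyclohexan-1-one (C6 epimer mixture) | O=C1[C@@](C)(CC=C)CCCC1C | intermediate
6 | (2R)-2,6-dimethyl-2-[(1E)-prop-1-en-1-yl]cyclohexan-1-one (C6 epimer mixture) | O=C1[C@@](C)(/C=C/C)CCCC1C | intermediate
7 | (2R)-2,6-dimethyl-2-(5-methyl-1,2,4-trioxolan-3-yl)cyclohexan-1-one (ozonide, isomer mixture) | O=C1[C@@](C)(C2OOC(C)O2)CCCC1C | intermediate (not isolated)
8 | (1R)-1,3-dimethyl-2-oxocyclohexane-1-carbaldehyde (C3 epimer mixture) | O=C1[C@@](C)(C=O)CCCC1C | intermediate (not isolated)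
9 | (1R,3S)-1,3-dimethyl-2-oxocyclohexane-1-carbaldehyde | O=C1[C@@](C)(C=O)CCC[C@@H]1C | intermediate
10 | 2-(dichloromethyl)-4,4,5,5-tetramethyl-1,3,2-dioxaborolane | ClC(Cl)B1OC(C)(C)C(C)(C)O1 | starting material
11 | geminal dichromium reagent (pinB)CH(CrCl2)2 (idealised, THF ligands omitted) | Cl[Cr](Cl)C([Cr](Cl)Cl)B1OC(C)(C)C(C)(C)O1 | intermediate (not isolated)
12 | (2R,6S)-2,6-dimethyl-2-[(E)-2-(4,4,5,5-tetramethyl-1,3,2-dioxaborolan-2-yl)ethenyl]cyclohexan-1-one | O=C1[C@@](C)(/C=C/B2OC(C)(C)C(C)(C)O2)CCC[C@@H]1C | intermediate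
13 | 4-methoxybenzyl alcohol | COc1ccc(CO)cc1 | starting material
14 | (2R,6S)-2-[(E)-2-(4-methoxybenzyloxy)ethenyl]-2,6-dimethylcyclohexan-1-one | O=C1[C@@](C)(/C=C/OCc2ccc(OC)cc2)CCC[C@@H]1C | intermediate
15 | 2,3-dibromoprop-1-ene | C=C(Br)CBr | starting material
16 | sodium (4-methoxyphenyl)methanolate | COc1ccc(C[O-])cc1.[Na+] | intermediate (not isolated)
17 | 1-{[(2-bromoprop-2-en-1-yl)oxy]methyl}-4-methoxybenzene | C=C(Br)COCc1ccc(OC)cc1 | intermediate
18 | ethynyltrimethylsilane | C#C[Si](C)(C)C | starting material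
19 | {3-[(4-methoxybenzyloxy)methyl]but-3-en-1-yn-1-yl}trimethylsilane | C=C(COCc1ccc(OC)cc1)C#C[Si](C)(C)C | intermediate
20 | 1-methoxy-4-{[(2-methylidenebut-3-yn-1-yl)oxy]methyl}benzene | C=C(COCc1ccc(OC)cc1)C#C | intermediate
21 | lithium acetylide of 20 | C=C(COCc1ccc(OC)cc1)C#[C-].[Li+] | intermediate (not isolated)
22 | (1R,2R,6S)-2-[(E)-2-(4-methoxybenzyloxy)ethenyl]-1-{3-[(4-methoxybenzyloxy)methyl]but-3-en-1-yn-1-yl}-2,6-dimethylcyclohexan-1-ol | O[C@@]1(C#CC(=C)COCc2ccc(OC)cc2)[C@@](C)(/C=C/OCc2ccc(OC)cc2)CCC[C@@H]1C | intermediate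
23 | (1S,2R,6S)-2-[(E)-2-(4-methoxybenzyloxy)ethenyl]-1-{(1E)-3-[(4-methoxybenzyloxy)methyl]buta-1,3-dien-1-yl}-2,6-dimethylcyclohexan-1-ol | O[C@@]1(/C=C/C(=C)COCc2ccc(OC)cc2)[C@@](C)(/C=C/OCc2ccc(OC)cc2)CCC[C@@H]1C | intermediate
24 | potassium alkoxide of 23 | [K+].[O-][C@@]1(/C=C/C(=C)COCc2ccc(OC)cc2)[C@@](C)(/C=C/OCc2ccc(OC)cc2)CCC[C@@H]1C | intermediate (not isolated)
25 | potassium (4S,5Z,7R,8S,9E)-8,12-bis(4-methoxybenzyloxy)germacra-5,9,11(13)-trien-5-olate | C1C[C@H](C)/C([O-])=C/[C@H](C(=C)COCc2ccc(OC)cc2)[C@@H](OCc2ccc(OC)cc2)/C=C(C)/C1.[K+] | intermediate (not isolated)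
26 | (4S,6S,7S,8S,9E)-6-hydroxy-8,12-bis(4-methoxybenzyloxy)germacra-9,11(13)-dien-5-one | C1C[C@H](C)C(=O)[C@@H](O)[C@H](C(=C)COCc2ccc(OC)cc2)[C@@H](OCc2ccc(OC)cc2)/C=C(C)/C1 | intermediate
27 | (4S,6S,7R,8S,9E)-6-(tert-butyldimethylsilyloxy)-8,12-bis(4-methoxybenzyloxy)germacra-9,11(13)-dien-5-one | C1C[C@H](C)C(=O)[C@@H](O[Si](C)(C)C(C)(C)C)[C@H](C(=C)COCc2ccc(OC)cc2)[C@@H](OCc2ccc(OC)cc2)/C=C(C)/C1 | intermediate
28 | (4S,6S,7R,8S,9E)-6-(tert-butyldimethylsilyloxy)-8,12-dihydroxygermacra-9,11(13)-dien-5-one | C1C[C@H](C)C(=O)[C@@H](O[Si](C)(C)C(C)(C)C)[C@H](C(=C)CO)[C@@H](O)/C=C(C)/C1 | intermediate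
29 | (4S,6S,7R,8S,9E)-6-(tert-butyldimethylsilyloxy)-8-hydroxy-5-oxogermacra-9,11(13)-dien-12-al | C1C[C@H](C)C(=O)[C@@H](O[Si](C)(C)C(C)(C)C)[C@H](C(=C)C=O)[C@@H](O)/C=C(C)/C1 | intermediate (not isolated)
30 | (4S,6S,7R,8S,9E)-6-(tert-butyldimethylsilyloxy)-12-hydroxy-8,12-epoxygermacra-9,11(13)-dien-5-one (lactol, C12 epimers) | C1C[C@H](C)C(=O)[C@@H](O[Si](C)(C)C(C)(C)C)[C@H](C(=C)C(O)O2)[C@@H]2/C=C(C)/C1 | intermediate (not isolated)
31 | (4S,6S,7R,8S,9E)-6-(tert-butyldimethylsilyloxy)-5-oxogermacra-9,11(13)-dien-12,8-olide | C1C[C@H](C)C(=O)[C@@H](O[Si](C)(C)C(C)(C)C)[C@H](C(=C)C(=O)O2)[C@@H]2/C=C(C)/C1 | intermediate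
32 | (4S,6S,7R,8R,9S,10S)-6-(tert-butyldimethylsilyloxy)-9,10-epoxy-5-oxogermacr-11(13)-en-12,8-olide | C1C[C@H](C)C(=O)[C@@H](O[Si](C)(C)C(C)(C)C)[C@H](C(=C)C(=O)O2)[C@@H]2[C@@H]3O[C@@]3(C)C1 | intermediate
33 | (4S,6S,7R,8R,9S,10R)-6-(tert-butyldimethylsilyloxy)-9,10-dihydroxy-5-oxogermacr-11(13)-en-12,8-olide | C1C[C@H](C)C(=O)[C@@H](O[Si](C)(C)C(C)(C)C)[C@H](C(=C)C(=O)O2)[C@@H]2[C@H](O)[C@](C)(O)C1 | intermediate
34 | (2E)-3-methylpent-2-enoic acid | CC/C(C)=C/C(=O)O | starting material
35 | (2E)-3-methylpent-2-enoic 2,4,6-trichlorobenzoic anhydride | CC/C(C)=C/C(=O)OC(=O)c1c(Cl)cc(Cl)cc1Cl | intermediate (not isolated)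
36 | (4S,6S,7R,8R,9S,10R)-6-(tert-butyldimethylsilyloxy)-10-hydroxy-9-[(2E)-3-methylpent-2-enoyloxy]-5-oxogermacr-11(13)-en-12,8-olide | C1C[C@H](C)C(=O)[C@@H](O[Si](C)(C)C(C)(C)C)[C@H](C(=C)C(=O)O2)[C@@H]2[C@H](OC(=O)/C=C(\C)CC)[C@](C)(O)C1 | intermediate
37 | (4S,6S,7S,8R,9S,10R)-6,10-dihydroxy-9-[(2E)-3-methylpent-2-enoyloxy]-5-oxogermacr-11(13)-en-12,8-olide | C=C1C(=O)O[C@@H]2[C@@H]1[C@H](O)C(=O)[C@@H](C)CCC[C@@](C)(O)[C@H]2OC(=O)/C=C(\C)CC | target

**Totals**
Total step count: 19. Longest linear sequence: 16 steps (steps 1–6, then 10–19); the enyne branch (steps 7–9) joins at step 10.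

**Three steps most likely to fail, with fallbacks**

Step 12 (ring expansion). Risk: the reactive chair of alkoxide 24 carries the two methyls 1,3-diaxial, so alkoxide fragmentation or enolate equilibration could compete with the rearrangement. The fallback sets out from 23 and comes back at 26, leaving the anionic manifold. Compound 23 is silylated with N-(trimethylsilyl)imidazole to the tertiary trimethylsilyl ether F1. F1 is rearranged thermally (toluene, sealed tube, 180–200 °C, neutral siloxy-Cope through the same chair) to the ring-expanded trimethylsilyl enol ether F2. F2 is oxidised with one equivalent of dimethyldioxirane at −78 °C followed by dilute citric acid (Rubottom oxidation on the outer face), which gives 26.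

Step 6 (enol ether). Risk: the Chan–Lam coupling with a benzylic alcohol that is not the solvent may stall at protodeboronation or homocoupling. The fallback sets out from 9 and comes back at 22; it makes the carbon–oxygen bond from an alkenyl iodide after the ketone has been used up. Takai iodo-olefination of 9 (CHI3, CrCl2, THF) gives the E-iodoalkene F3. Lithium acetylide 21 is added to F3 as in step 10 to give the iodoalkenyl carbinol F4. Copper-catalysed etherification of F4 with 13 (CuI, 3,4,7,8-tetramethyl-1,10-phenanthroline, Cs2CO3, toluene, 80 °C, retention of olefin geometry) gives 22. With no ketone left, the basic coupling cannot epimerise C6.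

Step 17 (epoxide opening). Risk: transannular chemistry typical of ten-membered rings (stable hemiketals, hydride shifts, elimination to allylic alcohols) or lactone migration to O9 in aqueous acid. The fallback sets out from 32 and comes back at 36, skipping 33. Epoxide 32 is opened directly with acid 34 (excess, 5 mol % camphorsulfonic acid, CH2Cl2, 0 °C) to the tertiary C10 ester F5 (attack at C10 with inversion, O9 free). The acyl group is then moved to the less hindered secondary O9 with catalytic DBU in toluene (1,2 O→O acyl shift through the cyclic orthoester, the secondary ester being the thermodynamic sink), which gives 36.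

**Further compounds**
F1 | step 12 | (1S,2R,6S)-trimethylsilyl ether of 23 | C[Si](C)(C)O[C@@]1(/C=C/C(=C)COCc2ccc(OC)cc2)[C@@](C)(/C=C/OCc2ccc(OC)cc2)CCC[C@@H]1C
F2 | step 12 | (4S,5Z,7R,8S,9E)-8,12-bis(4-methoxybenzyloxy)-5-(trimethylsilyloxy)germacra-5,9,11(13)-triene | C1C[C@H](C)/C(O[Si](C)(C)C)=C/[C@H](C(=C)COCc2ccc(OC)cc2)[C@@H](OCc2ccc(OC)cc2)/C=C(C)/C1
F3 | step 6 | (2R,6S)-2-[(E)-2-iodoethenyl]-2,6-dimethylcyclohexan-1-one | O=C1[C@@](C)(/C=C/I)CCC[C@@H]1C
F4 | step 6 | (1R,2R,6S)-2-[(E)-2-iodoethenyl]-1-{3-[(4-methoxybenzyloxy)methyl]but-3-en-1-yn-1-yl}-2,6-dimethylcyclohexan-1-ol | O[C@@]1(C#CC(=C)COCc2ccc(OC)cc2)[C@@](C)(/C=C/I)CCC[C@@H]1C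
F5 | step 17 | (4S,6S,7R,8R,9S,10R)-6-(tert-butyldimethylsilyloxy)-9-hydroxy-10-[(2E)-3-methylpent-2-enoyloxy]-5-oxogermacr-11(13)-en-12,8-olide | C1C[C@H](C)C(=O)[C@@H](O[Si](C)(C)C(C)(C)C)[C@H](C(=C)C(=O)O2)[C@@H]2[C@H](O)[C@](C)(OC(=O)/C=C(\C)CC)C1
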